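**Plan**
Retrosynthesis: the C7–CH2/pyranone C3 bond and the C5–acyl bond are cut first, then the O1–C2 bond of ring B (back to an ortho-prenyl phenol), and last ring A itself at C7–C7a and C5–C6 (with C3a–C7a), which leaves a 3-methoxy-4-prenylcyclobutenone and a siloxyalkyne.
Enabling feature: ring A (C3a, C4, C5, C6, C7, C7a) is a hexasubstituted phloroglucinol whose oxygens differ in role. O at C7a is the ring B ether, and O at C4 and C6 are free hydroxyls flanking the C5 acyl group. A cyclobutenone/siloxyalkyne benzannulation delivers this pattern as free OH (C7a), methyl ether (C4) and silyl ether (C6), with C5 the only ring CH.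
Forward: a ketene/methoxyethyne (2+2) gives the cyclobutenone, and heating with the siloxyalkyne builds ring A. Ring B is closed by the lone phenol on an epoxide. C5 is then brominated and acylated, the pyranone is joined at C7 by ionising a benzylic methyl ether, and demethylation, dehydration and desilylation finish.
Stereochemistry: C2 comes from a Shi epoxidation with the L-fructose-derived ketone followed by invertive 5-exo closure. The acyl stereocentre is carried in from (R)-2-methylbutanoic acid.
Group choices: the C4 oxygen is a methyl ether so that chelation-assisted cleavage next to the ketone is mild. C7 carries CH2OMe, which is ionised directly and needs no deprotection. The propan-2-ol side chain is dehydrated only after all Lewis-acid steps, because a 2-isopropenyl dihydrobenzofuran is opened by them.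

Key step: step 5

Assumption: (R)-2-methylbutanoic acid and the L-fructose-derived Shi ketone are taken as purchasable; ring atoms are numbered as in 1-benzofuran (O1, C2, C3, C3a, C4–C7, C7a).

**Route**

Step 1
Reactants: 1 2-chloro-1,1-dimethoxyethane
Product: 3 methoxyethyne, via sodium methoxyethynide 2 (not isolated)
Conditions: NaNH2 (3 equiv), liq. NH3, −33 °C; sat. aq. NaCl, −70 °C; distilled into cold Et2O
Reagents that add atoms: none
Why: Twofold amide-induced β-elimination (methanol, then HCl) from the α-chloro acetal is the classical synthesis of 1-alkoxyalkynes, and the third equivalent of base holds the product as its sodium acetylide until the cold quench.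

Step 2
Reactants: 4 5-methylhex-4-enoic acid
Product: 5 5-methylhex-4-enoyl chloride
Conditions: (COCl)2, DMF (cat.), CH2Cl2, 0 → 25 °C
Reagents that add atoms: oxalyl chloride, O=C(Cl)C(=O)Cl
Why: Acid chloride formation through the chloroiminium (Vilsmeier-type) catalyst is mild enough to leave the trisubstituted olefin alone, and the gaseous by-products leave a chloride that can be used crude.

Step 3
Reactants: 5 5-methylhex-4-enoyl chloride; 3 methoxyethyne
Product: 7 3-methoxy-4-(3-methylbut-2-en-1-yl)cyclobut-2-en-1-one (racemic), via prenylketene 6 (not isolated)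
Conditions: 3 (2 equiv), Et3N (slow addition), Et2O, 0 → 25 °C
Reagents that add atoms: none
Why: Dehydrochlorination should give the aldoketene, which is trapped in a ketene–ynol ether (2+2) cycloaddition in which the nucleophilic alkyne CH bonds to the ketene carbonyl carbon, the established route to 4-alkyl-3-alkoxycyclobutenones; slow base addition and excess alkyne hold back ketene dimerisation, and the new stereocentre may be racemic because step 5 erases it.

Step 4
Reactants: 8 3-methoxyprop-1-yne
Product: 11 [(3-methoxyprop-1-yn-1-yl)oxy]tri(propan-2-yl)silane, via lithium acetylide 9 (not isolated), via lithium ynolate 10 (not isolated)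
Conditions: n-BuLi, THF, −78 °C; LiOOt-Bu (from t-BuOOH and LiHMDS), −78 → 0 °C; TIPSOTf, −78 → 0 °C
Reagents that add atoms: tert-butyl hydroperoxide (used as LiOOt-Bu), CC(C)(C)OO; tri(propan-2-yl)silyl trifluoromethanesulfonate, CC(C)[Si](OS(=O)(=O)C(F)(F)F)(C(C)C)C(C)C
Why: Electrophilic oxygen transfer from the lithium peroxide to the acetylide (acetylide-to-ynolate oxidation) and O-silylation by the bulky silyl triflate is the standard preparation of triisopropylsiloxyalkynes, and at these temperatures the ynolate should not expel the poor methoxide leaving group.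

Step 5
Reactants: 7 3-methoxy-4-(3-methylbut-2-en-1-yl)cyclobut-2-en-1-one; 11 [(3-methoxyprop-1-yn-1-yl)oxy]tri(propan-2-yl)silane
Product: 15 5-methoxy-2-(methoxymethyl)-6-(3-methylbut-2-en-1-yl)-3-{[tri(propan-2-yl)silyl]oxy}phenol, via vinylketene 12 (not isolated), via vinylcyclobutenone 13 (not isolated), via dienylketene 14 (not isolated)
Conditions: 11 (1.3 equiv), toluene (degassed), 90 °C then 110 °C, sealed tube
Reagents that add atoms: none
Why: Thermal 4π electrocyclic opening of 7 should give vinylketene 12; the alkyne carbon of 11 that is β to oxygen adds to the ketene carbonyl carbon in a (2+2) cycloaddition to give 13, whose 4π opening to dienylketene 14 and 6π electrocyclisation re-form the C3a–C7a bond, and tautomerisation gives the phenol. This is the Danheiser benzannulation as practised with siloxyalkynes (giving resorcinol monosilyl ethers), applied here to a 3-alkoxycyclobutenone. Ring A is closed by a thermal disrotatory 6π electrocyclisation of the dienylketene, the C7–C7a and C5–C6 bonds having been made in the cycloaddition. No stereocentre is formed, and the one in racemic 7 is destroyed on ring opening, so the olefin geometry of 12 is without consequence. The step needs regioselectivity in the ketene–alkyne union, which the polarisation of the silyl ynol ether secures, so that the ketene oxygen ends at C7a between the prenyl and methoxymethyl carbons. The product should therefore carry one free hydroxyl (the future ring B oxygen), a methyl ether at C4, a silyl ether at C6 and hydrogen only at C5.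

Step 6
Reactants: 15 the phenol from step 5
Product: 16 5-methoxy-2-(methoxymethyl)-6-(3-methylbut-2-en-1-yl)-3-{[tri(propan-2-yl)silyl]oxy}phenyl acetate
Conditions: Ac2O, Et3N, DMAP (cat.), CH2Cl2, 25 °C
Reagents that add atoms: acetic anhydride, CC(=O)OC(C)=O
Why: DMAP-catalysed O-acylation caps the single phenol so that no electron-rich phenolate with a free para position meets the oxidant of step 7, and the acetate comes off under the basic conditions that close ring B.

Step 7
Reactants: 16 the aryl acetate from step 6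
Product: 17 6-{[(2S)-3,3-dimethyloxiran-2-yl]methyl}-5-methoxy-2-(methoxymethyl)-3-{[tri(propan-2-yl)silyl]oxy}phenyl acetate
Conditions: L-fructose-derived Shi ketone (30 mol%), KHSO5 (as Oxone, 2KHSO5·KHSO4·K2SO4), K2CO3, Bu4NHSO4, MeCN/CH2(OMe)2/aq. Na2B4O7–Na2EDTA buffer (pH 10.5), 0 °C
Reagents that add atoms: potassium peroxymonosulfate, [K+].[O-]S(=O)(=O)OO
Why: Shi asymmetric epoxidation: the chiral dioxirane formed in situ transfers oxygen to the electron-rich trisubstituted olefin through the spiro transition state, and the L-configured ketone selects the face that gives the (S)-epoxide (the D-configured catalyst gives R with olefins of this type).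

Step 8
Reactants: 17 the (S)-epoxide from step 7
Product: 19 2-[(2R)-4-methoxy-7-(methoxymethyl)-6-{[tri(propan-2-yl)silyl]oxy}-2,3-dihydro-1-benzofuran-2-yl]propan-2-ol, via potassium phenolate 18 (not isolated)
Conditions: K2CO3, MeOH, 0 → 25 °C
Reagents that add atoms: none
Why: Methanolysis of the aryl acetate frees the phenolate, which opens the epoxide at its less substituted carbon in a 5-exo-tet SN2 reaction with inversion, so that the (S)-epoxide becomes the (2R)-dihydrobenzofuran of ring B; basic closure avoids the 6-endo chroman that acid would favour.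

Step 9
Reactants: 19 the dihydrobenzofuran alcohol from step 8
Product: 20 2-[(2R)-5-bromo-4-methoxy-7-(methoxymethyl)-6-{[tri(propan-2-yl)silyl]oxy}-2,3-dihydro-1-benzofuran-2-yl]propan-2-ol
Conditions: NBS, MeCN, −20 → 0 °C
Reagents that add atoms: N-bromosuccinimide, O=C1CCC(=O)N1Br
Why: Electrophilic aromatic bromination can only go to C5, the one unsubstituted ring carbon, which is activated by two ortho oxygens and one para oxygen.

Step 10
Reactants: 21 (2R)-2-methylbutanoic acid
Product: 23 (2R)-N-methoxy-N,2-dimethylbutanamide, via acyl imidazole 22 (not isolated)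
Conditions: CDI, CH2Cl2, 0 → 25 °C; then MeNHOMe·HCl
Reagents that add atoms: N,O-dimethylhydroxylamine hydrochloride, CNOC.Cl
Why: Weinreb amide formation through the acyl imidazole needs no strong base, so the α-stereocentre of the chiral-pool acid is not put at risk.

Step 11
Reactants: 20 the aryl bromide from step 9; 23 (2R)-N-methoxy-N,2-dimethylbutanamide
Product: 25 (2R)-1-[(2R)-2-(2-hydroxypropan-2-yl)-4-methoxy-7-(methoxymethyl)-6-{[tri(propan-2-yl)silyl]oxy}-2,3-dihydro-1-benzofuran-5-yl]-2-methylbutan-1-one, via dilithio species 24 (not isolated)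
Conditions: n-BuLi (2.2 equiv), THF, −78 °C; then 23, −78 → −40 °C; aq. NH4Cl
Reagents that add atoms: none
Why: After deprotonation of the tertiary alcohol, bromine–lithium exchange gives the C5 aryllithium, which adds to the Weinreb amide to form a chelated tetrahedral adduct that collapses to the ketone only on work-up, so over-addition is excluded and the α-stereocentre never sits next to a free carbonyl under basic conditions; the low temperature keeps the ortho silyl group on oxygen.

Step 12
Reactants: 26 pentan-3-one
Product: 27 trimethyl(pent-2-en-3-yloxy)silane (E/Z mixture)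
Conditions: TMSCl, Et3N, DMF, 80 °C
Reagents that add atoms: chlorotrimethylsilane, C[Si](C)(C)Cl
Why: Enol silylation of a symmetrical ketone under equilibrating amine conditions has no regiochemical issue, and the double-bond geometry is lost in the next step.

Step 13
Reactants: 27 trimethyl(pent-2-en-3-yloxy)silane; 28 propanedioyl dichloride (malonyl dichloride)
Product: 29 6-ethyl-4-hydroxy-5-methyl-2H-pyran-2-one
Conditions: Et2O, −78 → 25 °C
Reagents that add atoms: none
Why: C-acylation of the silyl enol ether by one acyl chloride and ring closure of the enolised β-diketo acid chloride through oxygen (the acylative pyranone annulation of enol ethers with malonyl dichloride) should give the 4-hydroxy-2-pyranone directly.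

Step 14
Reactants: 25 the ketone from step 11; 29 6-ethyl-4-hydroxy-5-methyl-2H-pyran-2-one
Product: 30 6-ethyl-4-hydroxy-3-{[(2R)-2-(2-hydroxypropan-2-yl)-4-methoxy-5-[(2R)-2-methylbutanoyl]-6-{[tri(propan-2-yl)silyl]oxy}-2,3-dihydro-1-benzofuran-7-yl]methyl}-5-methyl-2H-pyran-2-one
Conditions: 29 (2 equiv), Sc(OTf)3 (10 mol%), MeCN, 25 → 40 °C
Reagents that add atoms: none
Why: Friedel–Crafts-type benzylation: the Lewis acid ionises the benzylic methyl ether, helped by the two ortho oxygens and the para oxygen of ring A, and C3 of the 4-hydroxy-2-pyranone, the nucleophilic carbon of this vinylogous acid, takes up the benzylic carbon, as in the known acid-catalysed C3-benzylation of 4-hydroxypyranones and 4-hydroxycoumarins by benzylic alcohols and ethers; O-alkylation is reversible under these conditions and C5 of ring A is already blocked.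

Step 15
Reactants: 30 the coupled methyl ether from step 14
Product: 31 6-ethyl-4-hydroxy-3-{[(2R)-4-hydroxy-2-(2-hydroxypropan-2-yl)-5-[(2R)-2-methylbutanoyl]-6-{[tri(propan-2-yl)silyl]oxy}-2,3-dihydro-1-benzofuran-7-yl]methyl}-5-methyl-2H-pyran-2-one
Conditions: MgI2·OEt2 (4 equiv), THF/toluene, 60 °C; aq. Na2S2O3
Reagents that add atoms: none
Why: Chelation-assisted O-demethylation: Mg2+ bridges the ketone oxygen and the ortho methoxy oxygen and iodide removes the methyl group by SN2, a method selective for an ether next to a carbonyl that should leave the bulky silyl ether, the ring B ether and the tertiary alcohol alone, whereas boron halides would turn the tertiary alcohol into a halide.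

Step 16
Reactants: 31 the C4 phenol from step 15
Product: 32 4-{[tert-butyl(dimethyl)silyl]oxy}-3-{[(2R)-4-{[tert-butyl(dimethyl)silyl]oxy}-2-(2-hydroxypropan-2-yl)-5-[(2R)-2-methylbutanoyl]-6-{[tri(propan-2-yl)silyl]oxy}-2,3-dihydro-1-benzofuran-7-yl]methyl}-6-ethyl-5-methyl-2H-pyran-2-one
Conditions: TBSCl, imidazole, DMF, 25 → 40 °C; used without chromatography
Reagents that add atoms: tert-butyl(chloro)dimethylsilane, CC(C)(C)[Si](C)(C)Cl
Why: Imidazole-promoted silylation covers the two acidic hydroxyls (the C4 phenol and the pyranone enol), which would otherwise consume the dehydrating agent, while the hindered tertiary alcohol does not react with a silyl chloride.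

Step 17
Reactants: 32 the bis-silylated tertiary alcohol from step 16
Product: 33 4-{[tert-butyl(dimethyl)silyl]oxy}-3-{[(2R)-4-{[tert-butyl(dimethyl)silyl]oxy}-5-[(2R)-2-methylbutanoyl]-2-(prop-1-en-2-yl)-6-{[tri(propan-2-yl)silyl]oxy}-2,3-dihydro-1-benzofuran-7-yl]methyl}-6-ethyl-5-methyl-2H-pyran-2-one
Conditions: Burgess reagent, toluene, 60 °C
Reagents that add atoms: none
Why: Burgess dehydration: the tertiary sulfamate ester undergoes syn elimination, and loss of one of six methyl hydrogens to give the isopropenyl group should be preferred over loss of the single hydrogen at C2, which would give a strained exocyclic enol ether; the C2 stereocentre is not involved.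

Step 18
Reactants: 33 the silylated isopropenyl compound from step 17
Product: 34 3-{[(2R)-4,6-dihydroxy-5-[(2R)-2-methylbutanoyl]-2-(prop-1-en-2-yl)-2,3-dihydro-1-benzofuran-7-yl]methyl}-6-ethyl-4-hydroxy-5-methyl-2H-pyran-2-one (CNP0199358.1)
Conditions: TBAF, AcOH, THF, 0 → 25 °C
Reagents that add atoms: none
Why: Fluoride-induced desilylation removes the two aryl silyl ethers and the pyranone silyl enol ether, and the acetic acid buffer keeps the medium from becoming basic enough to epimerise the ketone or to open ring B.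

**Compound list**
1 | 2-chloro-1,1-dimethoxyethane | ClCC(OC)OC | starting material
2 | sodium methoxyethynide | [Na]C#COC | intermediate
3 | methoxyethyne | C#COC | intermediate
4 | 5-methylhex-4-enoic acid | CC(C)=CCCC(=O)O | starting material
5 | 5-methylhex-4-enoyl chloride | CC(C)=CCCC(=O)Cl | intermediate
6 | 5-methylhexa-1,4-dien-1-one (prenylketene) | CC(C)=CCC=C=O | intermediate
7 | 3-methoxy-4-(3-methylbut-2-en-1-yl)cyclobut-2-en-1-one (racemic) | COC1=CC(=O)C1CC=C(C)C | intermediate
8 | 3-methoxyprop-1-yne | COCC#C | starting material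
9 | lithium 3-methoxyprop-1-yn-1-ide | [Li]C#CCOC | intermediate
10 | lithium 3-methoxyprop-1-yn-1-olate | [Li]OC#CCOC | intermediate
11 | [(3-methoxyprop-1-yn-1-yl)oxy]tri(propan-2-yl)silane | COCC#CO[Si](C(C)C)(C(C)C)C(C)C | intermediate
12 | 3-methoxy-7-methylocta-1,3,6-trien-1-one (vinylketene) | O=C=CC(OC)=CCC=C(C)C | intermediate
13 | 4-(1-methoxy-5-methylhexa-1,4-dien-1-yl)-2-(methoxymethyl)-3-{[tri(propan-2-yl)silyl]oxy}cyclobut-2-en-1-one | COCC1=C(O[Si](C(C)C)(C(C)C)C(C)C)C(C(OC)=CCC=C(C)C)C1=O | intermediate
14 | 5-methoxy-2-(methoxymethyl)-9-methyl-3-{[tri(propan-2-yl)silyl]oxy}deca-1,3,5,8-tetraen-1-one (dienylketene) | COCC(=C=O)C(O[Si](C(C)C)(C(C)C)C(C)C)=CC(OC)=CCC=C(C)C | intermediate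
15 | 5-methoxy-2-(methoxymethyl)-6-(3-methylbut-2-en-1-yl)-3-{[tri(propan-2-yl)silyl]oxy}phenol | CC(C)=CCc1c(O)c(COC)c(O[Si](C(C)C)(C(C)C)C(C)C)cc1OC | intermediate
16 | 5-methoxy-2-(methoxymethyl)-6-(3-methylbut-2-en-1-yl)-3-{[tri(propan-2-yl)silyl]oxy}phenyl acetate | CC(C)=CCc1c(OC(C)=O)c(COC)c(O[Si](C(C)C)(C(C)C)C(C)C)cc1OC | intermediate
17 | 6-{[(2S)-3,3-dimethyloxiran-2-yl]methyl}-5-methoxy-2-(methoxymethyl)-3-{[tri(propan-2-yl)silyl]oxy}phenyl acetate | CC1(C)O[C@H]1Cc1c(OC(C)=O)c(COC)c(O[Si](C(C)C)(C(C)C)C(C)C)cc1OC | intermediate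
18 | potassium 6-{[(2S)-3,3-dimethyloxiran-2-yl]methyl}-5-methoxy-2-(methoxymethyl)-3-{[tri(propan-2-yl)silyl]oxy}phenolate | CC1(C)O[C@H]1Cc1c([O-])c(COC)c(O[Si](C(C)C)(C(C)C)C(C)C)cc1OC.[K+] | intermediate
19 | 2-[(2R)-4-methoxy-7-(methoxymethyl)-6-{[tri(propan-2-yl)silyl]oxy}-2,3-dihydro-1-benzofuran-2-yl]propan-2-ol | CC(C)(O)[C@H]1Cc2c(OC)cc(O[Si](C(C)C)(C(C)C)C(C)C)c(COC)c2O1 | intermediate
20 | 2-[(2R)-5-bromo-4-methoxy-7-(methoxymethyl)-6-{[tri(propan-2-yl)silyl]oxy}-2,3-dihydro-1-benzofuran-2-yl]propan-2-ol | CC(C)(O)[C@H]1Cc2c(OC)c(Br)c(O[Si](C(C)C)(C(C)C)C(C)C)c(COC)c2O1 | intermediate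
21 | (2R)-2-methylbutanoic acid | CC[C@@H](C)C(=O)O | starting material
22 | (2R)-1-(1H-imidazol-1-yl)-2-methylbutan-1-one | CC[C@@H](C)C(=O)n1ccnc1 | intermediate
23 | (2R)-N-methoxy-N,2-dimethylbutanamide | CC[C@@H](C)C(=O)N(C)OC | intermediate
24 | lithium 2-[(2R)-5-lithio-4-methoxy-7-(methoxymethyl)-6-{[tri(propan-2-yl)silyl]oxy}-2,3-dihydro-1-benzofuran-2-yl]propan-2-olate | CC(C)(O[Li])[C@H]1Cc2c(OC)c([Li])c(O[Si](C(C)C)(C(C)C)C(C)C)c(COC)c2O1 | intermediate
25 | (2R)-1-[(2R)-2-(2-hydroxypropan-2-yl)-4-methoxy-7-(methoxymethyl)-6-{[tri(propan-2-yl)silyl]oxy}-2,3-dihydro-1-benzofuran-5-yl]-2-methylbutan-1-one | CC(C)(O)[C@H]1Cc2c(OC)c(C(=O)[C@H](C)CC)c(O[Si](C(C)C)(C(C)C)C(C)C)c(COC)c2O1 | intermediate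
26 | pentan-3-one | CCC(=O)CC | starting material
27 | trimethyl(pent-2-en-3-yloxy)silane (E/Z mixture) | CC=C(CC)O[Si](C)(C)C | intermediate
28 | propanedioyl dichloride | O=C(Cl)CC(=O)Cl | starting material
29 | 6-ethyl-4-hydroxy-5-methyl-2H-pyran-2-one | CCc1oc(=O)cc(O)c1C | intermediate
30 | 6-ethyl-4-hydroxy-3-{[(2R)-2-(2-hydroxypropan-2-yl)-4-methoxy-5-[(2R)-2-methylbutanoyl]-6-{[tri(propan-2-yl)silyl]oxy}-2,3-dihydro-1-benzofuran-7-yl]methyl}-5-methyl-2H-pyran-2-one | CC(C)(O)[C@H]1Cc2c(OC)c(C(=O)[C@H](C)CC)c(O[Si](C(C)C)(C(C)C)C(C)C)c(Cc3c(O)c(C)c(CC)oc3=O)c2O1 | intermediate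
31 | 6-ethyl-4-hydroxy-3-{[(2R)-4-hydroxy-2-(2-hydroxypropan-2-yl)-5-[(2R)-2-methylbutanoyl]-6-{[tri(propan-2-yl)silyl]oxy}-2,3-dihydro-1-benzofuran-7-yl]methyl}-5-methyl-2H-pyran-2-one | CC(C)(O)[C@H]1Cc2c(O)c(C(=O)[C@H](C)CC)c(O[Si](C(C)C)(C(C)C)C(C)C)c(Cc3c(O)c(C)c(CC)oc3=O)c2O1 | intermediate
32 | 4-{[tert-butyl(dimethyl)silyl]oxy}-3-{[(2R)-4-{[tert-butyl(dimethyl)silyl]oxy}-2-(2-hydroxypropan-2-yl)-5-[(2R)-2-methylbutanoyl]-6-{[tri(propan-2-yl)silyl]oxy}-2,3-dihydro-1-benzofuran-7-yl]methyl}-6-ethyl-5-methyl-2H-pyran-2-one | CC(C)(O)[C@H]1Cc2c(O[Si](C)(C)C(C)(C)C)c(C(=O)[C@H](C)CC)c(O[Si](C(C)C)(C(C)C)C(C)C)c(Cc3c(O[Si](C)(C)C(C)(C)C)c(C)c(CC)oc3=O)c2O1 | intermediate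
33 | 4-{[tert-butyl(dimethyl)silyl]oxy}-3-{[(2R)-4-{[tert-butyl(dimethyl)silyl]oxy}-5-[(2R)-2-methylbutanoyl]-2-(prop-1-en-2-yl)-6-{[tri(propan-2-yl)silyl]oxy}-2,3-dihydro-1-benzofuran-7-yl]methyl}-6-ethyl-5-methyl-2H-pyran-2-one | C=C(C)[C@H]1Cc2c(O[Si](C)(C)C(C)(C)C)c(C(=O)[C@H](C)CC)c(O[Si](C(C)C)(C(C)C)C(C)C)c(Cc3c(O[Si](C)(C)C(C)(C)C)c(C)c(CC)oc3=O)c2O1 | intermediate
34 | 3-{[(2R)-4,6-dihydroxy-5-[(2R)-2-methylbutanoyl]-2-(prop-1-en-2-yl)-2,3-dihydro-1-benzofuran-7-yl]methyl}-6-ethyl-4-hydroxy-5-methyl-2H-pyran-2-one | C=C(C)[C@H]1Cc2c(O)c(C(=O)[C@H](C)CC)c(O)c(Cc3c(O)c(C)c(CC)oc3=O)c2O1 | target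

**Step count and risks**

Total step count: 18.
Longest linear sequence: 13 steps (4 → 5 → 7 → 15 → 16 → 17 → 19 → 20 → 25 → 30 → 31 → 32 → 33 → 34; the branch from 1 is equally long).

Steps most likely to fail:

Step 5. The methoxy cyclobutenone may need more heat to open than the siloxyalkyne and the product tolerate. Alkyne decomposition, thermal loss of methanol from the ortho-hydroxybenzyl ether of the product, and O-acylation of the product phenol by unconsumed vinylketene would then compete with the cascade. The fallback generates the same vinylketene 12 near room temperature by 1,4-dehydrochlorination instead of electrocyclic opening; it sets out from siloxyalkyne 11 and comes back at phenol 15. The dianion of methyl acetoacetate (NaH, then n-BuLi, THF, 0 °C) is alkylated at its terminal carbon with 1-bromo-3-methylbut-2-ene to give methyl 7-methyl-3-oxooct-6-enoate F1. Trimethyl orthoformate with catalytic acid in methanol turns it into the enol ether methyl (2E)-3-methoxy-7-methylocta-2,6-dienoate F2. LiOH hydrolysis gives (2E)-3-methoxy-7-methylocta-2,6-dienoic acid F3, and oxalyl chloride gives (2E)-3-methoxy-7-methylocta-2,6-dienoyl chloride F4. Slow addition of Et3N to F4 and 11 in toluene at 25 °C should remove HCl across C2–C4 to give 12, which enters the same (2+2), 4π-opening and 6π-closure sequence on warming to 80 °C and ends at 15.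

Step 11. The doubly ortho-substituted aryllithium may add too slowly to the amide, so that oxygen-to-carbon silyl migration within the aryllithium or proton transfer from the amide takes over and the bromide is simply reduced. The fallback uses a far more electrophilic and less hindered carbonyl partner and restores the ketone by oxidation; it sets out from bromide 20 and amide 23 and comes back at ketone 25. LiAlH4 (THF, −78 °C) reduces 23 to (2R)-2-methylbutanal F5, which is used at once and cold to keep its configuration. The dilithio species 24, made from 20 as in step 11, adds to F5 at −78 °C to give (2R)-1-[(2R)-2-(2-hydroxypropan-2-yl)-4-methoxy-7-(methoxymethyl)-6-{[tri(propan-2-yl)silyl]oxy}-2,3-dihydro-1-benzofuran-5-yl]-2-methylbutan-1-ol F6 as a mixture at the new carbinol carbon. The mixture does not matter, because Dess–Martin periodinane (NaHCO3, CH2Cl2) oxidises both epimers to 25.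

Step 14. Ionisation of the benzylic ether next to the bulky silyl ether may be sluggish. Oxygen nucleophiles (the pyranone oxygen, or the tertiary hydroxyl closing a seven-membered ether) may trap the benzylic carbon without reverting, or the acid may strip the aryl silyl ether. The fallback reverses the polarity at the benzylic carbon; it sets out from ketone 25 and comes back at 30. DDQ in wet CH2Cl2 oxidises the benzylic methyl ether to (2R)-2-(2-hydroxypropan-2-yl)-4-methoxy-5-[(2R)-2-methylbutanoyl]-6-{[tri(propan-2-yl)silyl]oxy}-2,3-dihydro-1-benzofuran-7-carbaldehyde F7. Knoevenagel condensation of F7 with pyranone 29 and conjugate reduction of the adduct by Hantzsch ester in the same flask (L-proline cat., CH2Cl2, 25 °C) should give 30.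

Further compounds
F1 | step 5 | methyl 7-methyl-3-oxooct-6-enoate | COC(=O)CC(=O)CCC=C(C)C
F2 | step 5 | methyl (2E)-3-methoxy-7-methylocta-2,6-dienoate | CO/C(CCC=C(C)C)=C/C(=O)OC
F3 | step 5 | (2E)-3-methoxy-7-methylocta-2,6-dienoic acid | CO/C(CCC=C(C)C)=C/C(=O)O
F4 | step 5 | (2E)-3-methoxy-7-methylocta-2,6-dienoyl chloride | CO/C(CCC=C(C)C)=C/C(=O)Cl
F5 | step 11 | (2R)-2-methylbutanal | CC[C@@H](C)C=O
F6 | step 11 | (2R)-1-[(2R)-2-(2-hydroxypropan-2-yl)-4-methoxy-7-(methoxymethyl)-6-{[tri(propan-2-yl)silyl]oxy}-2,3-dihydro-1-benzofuran-5-yl]-2-methylbutan-1-ol (both carbinol epimers) | CC(C)(O)[C@H]1Cc2c(OC)c(C(O)[C@H](C)CC)c(O[Si](C(C)C)(C(C)C)C(C)C)c(COC)c2O1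
F7 | step 14 | (2R)-2-(2-hydroxypropan-2-yl)-4-methoxy-5-[(2R)-2-methylbutanoyl]-6-{[tri(propan-2-yl)silyl]oxy}-2,3-dihydro-1-benzofuran-7-carbaldehyde | CC(C)(O)[C@H]1Cc2c(OC)c(C(=O)[C@H](C)CC)c(O[Si](C(C)C)(C(C)C)C(C)C)c(C=O)c2O1
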